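## The problem

The target is an open-chain ester in which (E)-4-geranyloxy-2-hydroxycinnamic acid acylates the secondary C6' hydroxyl of a 7-O-alkylcoumarin whose C1'–C8' chain is an (E)-geranyl unit oxidised at C6' and C7'. The coumarin and the resorcinol-type benzene ring can both be bought, so no ring has to be made; the work lies in building the oxidised C10 chain and in ordering three heteroatom links: the aryl ether at C1', the ester at C6', and the free phenol ortho to the cinnamate, which must be told apart from the phenol of umbelliferone. There is one stereocenter, C6' (R); it is remote from everything else, so nothing in the molecule can control it and it must be set by a reagent or catalyst. Three alkenes (C2'=C3', the geranyl C2=C3 and the cinnamate) must be E and stay E. Several groups are fragile: the two allyl aryl ethers ionise under protic or Lewis acid and with zerovalent palladium; the (E)-2-hydroxycinnamate lactonises with loss of the alcohol once light or base turns it Z; the C6' ester next to a free tertiary hydroxyl can migrate under base; the coumarin lactone and the trisubstituted alkenes rule out hydroxide at the end, hydrogenation and strong electrophiles. The feature that opens the key step is that C6' sits between C7', which carries oxygen and two methyl groups but no hydrogen, and the C5'H2–C4'H2 link. C6' can therefore be the carbonyl carbon of a non-enolisable α-silyloxy aldehyde and C5' the zinc-bearing carbon of a chain that already holds the E C2'=C3' alkene.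

## Retrosynthesis

**28 from 27.** The last bonds cut are the two O–Si bonds of 27, at the phenol and at C7'. Silicon on both oxygens lets one buffered fluoride treatment finish the synthesis. An acid-labile or hydrogenolysable phenol group would put the allyl aryl ethers or the alkenes at risk. 27 has the full skeleton but lacks the two functions that make the target fragile (the phenol that allows lactonisation, the tertiary hydroxyl that allows acyl shift). The forward step must be buffered so that neither acyl migration nor E/Z isomerisation sets in.

**27 from 18 and 25.** The ester C(=O)–O bond at C6' is cut, which divides the molecule into two halves of similar size: the coumarin alcohol 18 and the silyl-protected cinnamic acid 25. The neighbouring choice, forming the C1'–O aryl ether last, would make a late Mitsunobu reaction choose between umbelliferone and the cinnamate phenol, or would demand a phenol protecting group orthogonal to fluoride. With the ether made first, a simple silyl ether on the phenol is enough. The forward reaction must acylate a secondary hydroxyl next to a quaternary carbon with retention, so the acid is activated and the alcohol is not.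

**18 from 16 and 17.** The C1'–O aryl ether bond is cut, giving diol 16 and umbelliferone 17. Attaching the coumarin after the organometallic steps keeps its lactone and enone away from zinc, lithium and titanium reagents. 16 is an aliphatic diol with one stereocenter. The forward Mitsunobu reaction must take the primary allylic hydroxyl and leave the hindered C6' hydroxyl alone, which their steric difference should ensure.

**16 from 15.** The O–CH2Ar bond of the 4-methoxybenzyl ether at C1' is cut. This group is chosen for C1' because it leaves oxidatively while the tertiary triethylsilyl ether stays, which a second silyl group could not do. It is also a poor allylic leaving group, unlike an ester, so it does not invite allylic substitution by organozinc species. The forward step must not oxidise the product allylic alcohol further.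

**15 from 10 and 14.** The C5'–C6' bond is cut, giving the mixed diorganozinc 10 and aldehyde 14; this is the disconnection that carries the plan. Cutting here makes the stereocenter and a skeletal bond together, and delivers C6'–OH free, C7'–O silylated and C1'–O benzylated, so no later step has to select among hydroxyls. Cutting C4'–C5' or C6'–C7' instead would leave an enolisable or less differentiated carbonyl partner. Both fragments are achiral and small. The forward reaction must select one enantioface of 14 under catalyst control, transfer only the functionalised chain from zinc, and add without reduction.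

**10 from 8, 7, 6, 5, 2 and 1.** The C–Zn bond of the chain is traced to iodide 8 by zinc insertion through the alkylzinc iodide 9. The second valence of zinc is filled with a (trimethylsilyl)methyl group, which does not transfer, so each molecule of 8 delivers its chain and none is spent as a dummy ligand. Iodide 8 comes from alcohol 7 by functional group exchange, and protecting-group changes lead through 6 to allylic alcohol 5. In 5 the C3'–CH3 and C2'–C1' bonds are cut, leading to the silyl ether 2 of but-3-yn-1-ol 1. Methylalumination and formaldehyde trapping fix the E alkene by syn addition and retention, whereas a Wittig-type construction of the same trisubstituted alkene would give mixtures. The Lewis-acidic aluminium step is placed on a simple silyl ether, before any stereocenter or acetal exists.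

**14 from 12 and 11.** The aldehyde is an oxidation-state adjustment of silyl ester 12, made from methyl 2-hydroxyisobutyrate 11. The silyl group is needed because the free α-hydroxy aldehyde dimerises. The forward reduction must stop at the aldehyde.

**25 from 23, 22, 21, 19 and 20.** The acid 25 is the selectively desilylated form of 24, made from hydroxy acid 23. The cinnamate C=C bond is cut by a Wittig disconnection to aldehyde 21 by way of ester 22, and the geranyl C–O bond leads to 2,4-dihydroxybenzaldehyde 19 and geranyl bromide 20. A Knoevenagel route is avoided because salicylaldehydes give coumarin acids there. The stabilised ylide tolerates the free phenol and gives the E alkene.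

## Roads not taken

Alternative 1: The coumarin ring would be closed late. The cut is the C4–C4a bond of the pyranone. The aryl propiolate A1, a 3-alkoxyphenyl ester carrying the finished chain as its 6',7'-acetonide, would cyclise under Ph3PAuCl/AgSbF6 (cationic monovalent gold). The arene attacks the activated alkyne in a 6-endo sense to give the 7-alkoxycoumarin A2.
- Merits: the step is mild and atom-economic. The stereocenter could come from an asymmetric dihydroxylation (K2OsO2(OH)4 with a cinchona alkaloid ligand) of the terminal alkene of a geranyl aryl ether, a dependable reaction that reaches the diol in fewer steps than the nine leading to 15 here.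
- Weak points: the key step is spent on a ring that is sold as 17. Closure can occur ortho or para to the alkoxy group. Gold and silver cations are π-acids toward the trisubstituted alkene and Lewis acids toward the allyl aryl ether and the acetonide. After A2 the acetonide must come off and the acylation must choose the secondary over the tertiary hydroxyl.
- Comparison: this road is shorter to the diol and probably at least as reliable in enantioselectivity. The chosen plan sets three things against that: C6' is formed together with a skeletal bond, with its oxygen neighbours already differentiated; no acetonide is put on and removed; and no carbophilic Lewis acid meets an allyl aryl ether.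

Alternative 2: The C3'–CH3 and C2'–C1' bonds would be made on a chiral alkyne. The acetonide alkyne A3 would undergo Cp2ZrCl2-catalysed addition of AlMe3; the alkenylalanate (after n-BuLi) would be trapped with paraformaldehyde to give allylic alcohol A4, one Mitsunobu reaction away from the coumarin ether.
- Merits: the E alkene is set by the same reliable syn-addition logic used here in step 2. The stereocenter would again come from asymmetric dihydroxylation, whose selectivity on trisubstituted alkenes is arguably more predictable than an addition to a hindered aldehyde. The step count is comparable or slightly lower.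
- Weak points: excess AlMe3 is a strong Lewis acid that can open a dioxolane by methyl transfer, and here the acetonide and the stereocenter sit three carbons from the reacting alkyne. The diol must be protected and deprotected, and the tertiary and secondary hydroxyls emerge undifferentiated.
- Comparison: alkene control is equal. The chosen plan moves the aluminium step to the achiral silyl ether 2 and builds the stereocenter afterwards, already differentiated.

Alternative 3: The C4'–C5' bond would be made by a Claisen rearrangement. The racemic allylic alcohol A5 would exchange with the hydroxy ketal A6 under weak acid and heat. The resulting allyl vinyl ether would rearrange to the hydroxy ketone A7, forming the bond, the E C2'=C3' alkene and the C6' carbonyl at once.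
- Merits: it is convergent on 17 from the start and short; a chair transition state should give the E alkene.
- Weak points: the stereocenter is not set and needs a separate enantioselective reduction of an α-hydroxy ketone whose free tertiary hydroxyl can bind the catalyst. An allyl aryl ether and a coumarin are heated with acid, where ionisation and aromatic Claisen shift are possible. A6 must be prepared.
- Comparison: this road is shorter than the chosen one and would be competitive if the reduction were selective. The chosen plan creates C6' in the bond-forming step itself and never heats an allyl aryl ether with acid.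

Key step: step 9

Remarks on the chemistry:
- The (1R,2R) enantiomer of the bis(sulfonamide) ligand is taken to deliver alkyl groups to the Si face of an aldehyde, as in its standard use. Aldehyde 14 needs Re-face attack to give R at C6', so the (1S,2S) ligand is specified.
- Zinc in 10 carries the functionalised chain and one (trimethylsilyl)methyl group as a non-transferable spectator ligand, so one molecule of iodide 8 supplies each molecule of 10.
- Metal alkoxides that are only protonated on aqueous work-up are counted as the product of their step. Organometallic species made by one reagent and consumed by a second are numbered.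

## Route

Step 1
Reactants: 1 but-3-yn-1-ol
Product: 2 tert-butyl(but-3-yn-1-yloxy)dimethylsilane
Conditions: TBSCl, imidazole, CH2Cl2, 0 °C to rt
Reagents that add atoms: tert-butyldimethylsilyl chloride, CC(C)(C)[Si](C)(C)Cl
Why: Silylation of a primary alcohol; a silyl ether is carried through zirconium-catalysed methylalumination, whereas an acetal could be opened by AlMe3.

Step 2
Reactants: 2 tert-butyl(but-3-yn-1-yloxy)dimethylsilane
Product: 5 (E)-5-(tert-butyldimethylsilyloxy)-3-methylpent-2-en-1-ol, via alkenyldimethylalane 3 (not isolated), via lithium alkenylalanate 4 (not isolated)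
Conditions: AlMe3, Cp2ZrCl2 (cat.), CH2Cl2, 0 °C to rt; n-BuLi, hexane, 0 °C; (CH2O)n, THF, rt; aq. work-up
Reagents that add atoms: trimethylaluminium, C[Al](C)C; paraformaldehyde (as formaldehyde), C=O
Why: Zirconium-catalysed syn methylalumination of a terminal alkyne puts CH3 on the internal carbon and aluminium on the terminal one. The alanate then adds to formaldehyde with retention, so CH2OH ends cis to the methyl group, which is the E alkene.

Step 3
Reactants: 5 (E)-5-(tert-butyldimethylsilyloxy)-3-methylpent-2-en-1-ol
Product: 6 tert-butyl({(E)-5-[(4-methoxybenzyl)oxy]-3-methylpent-3-en-1-yl}oxy)dimethylsilane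
Conditions: NaH, 4-methoxybenzyl chloride, n-Bu4NI (cat.), THF–DMF, 0 °C to rt
Reagents that add atoms: 4-methoxybenzyl chloride, COc1ccc(CCl)cc1
Why: Williamson etherification of the primary allylic alkoxide. The ether is stable to zinc and titanium reagents, is a poor allylic leaving group, and is later removed oxidatively without touching silicon.

Step 4
Reactants: 6 tert-butyl({(E)-5-[(4-methoxybenzyl)oxy]-3-methylpent-3-en-1-yl}oxy)dimethylsilane
Product: 7 (E)-5-[(4-methoxybenzyl)oxy]-3-methylpent-3-en-1-ol
Conditions: TBAF, THF, rt
Reagents that add atoms: none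
Why: Fluoride cleavage of the primary silyl ether; the 4-methoxybenzyl ether and the alkene are inert.

Step 5
Reactants: 7 (E)-5-[(4-methoxybenzyl)oxy]-3-methylpent-3-en-1-ol
Product: 8 1-({[(E)-5-iodo-3-methylpent-2-en-1-yl]oxy}methyl)-4-methoxybenzene
Conditions: I2, PPh3, imidazole, CH2Cl2, 0 °C, dark
Reagents that add atoms: iodine, II
Why: Appel-type iodination of a primary alcohol through the alkoxyphosphonium iodide (SN2); the neutral conditions leave the allylic ether and the alkene geometry alone.

Step 6
Reactants: 8 1-({[(E)-5-iodo-3-methylpent-2-en-1-yl]oxy}methyl)-4-methoxybenzene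
Product: 10 {(E)-5-[(4-methoxybenzyl)oxy]-3-methylpent-3-en-1-yl}[(trimethylsilyl)methyl]zinc, via alkylzinc iodide 9 (not isolated)
Conditions: Zn dust (activated with BrCH2CH2Br and Me3SiCl), THF, 35 °C; Me3SiCH2Li, pentane, −78 °C to 0 °C; THF and pentane removed under vacuum, residue taken up in toluene and filtered from LiI under argon
Reagents that add atoms: zinc, [Zn]; (trimethylsilyl)methyllithium, [Li]C[Si](C)(C)C
Why: Oxidative insertion of activated zinc into a primary alkyl iodide gives the alkylzinc iodide 9, and salt metathesis with Me3SiCH2Li replaces iodide by a (trimethylsilyl)methyl group, a ligand known not to transfer from zinc, so each molecule of 8 delivers its chain. The 4-methoxybenzyl ether and the trisubstituted alkene are inert to organozinc species, and removing LiI and THF keeps halide salts and donor solvent out of the titanium-catalysed step.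

Step 7
Reactants: 11 methyl 2-hydroxy-2-methylpropanoate
Product: 12 methyl 2-methyl-2-(triethylsilyloxy)propanoate
Conditions: Et3SiOTf, 2,6-lutidine, CH2Cl2, 0 °C
Reagents that add atoms: triethylsilyl trifluoromethanesulfonate, CC[Si](CC)(CC)OS(=O)(=O)C(F)(F)F
Why: Silylation of a tertiary α-hydroxy ester calls for the silyl triflate. The triethylsilyl group keeps the later aldehyde monomeric and bulky, yet leaves with buffered fluoride at the end.

Step 8
Reactants: 12 methyl 2-methyl-2-(triethylsilyloxy)propanoate
Product: 14 2-methyl-2-(triethylsilyloxy)propanal, via aluminium hemiacetal 13 (not isolated)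
Conditions: i-Bu2AlH, CH2Cl2, −78 °C; then aq. potassium sodium tartrate
Reagents that add atoms: none
Why: Partial reduction of an ester with i-Bu2AlH. The tetrahedral aluminium hemiacetal 13 persists at −78 °C and releases the aldehyde only on work-up, which guards against over-reduction. The product has no α-hydrogen and cannot enolise.

Step 9
Reactants: 10 {(E)-5-[(4-methoxybenzyl)oxy]-3-methylpent-3-en-1-yl}[(trimethylsilyl)methyl]zinc; 14 2-methyl-2-(triethylsilyloxy)propanal
Product: 15 (R,E)-8-[(4-methoxybenzyl)oxy]-2,6-dimethyl-2-(triethylsilyloxy)oct-6-en-3-ol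
Conditions: Ti(OiPr)4 (2 equiv), (1S,2S)-1,2-bis(trifluoromethanesulfonamido)cyclohexane (8 mol %), toluene, 45 °C then −40 °C; 10 (1.6 equiv), then 14, −20 °C; then aq. NH4Cl
Reagents that add atoms: none
Why: The bis(sulfonamide) binds Ti(OiPr)4 as a chiral bis(sulfonamido)titanium diisopropoxide, a Lewis acid that takes up aldehyde 14 at its carbonyl oxygen; the functionalised alkyl group of 10 passes from zinc to titanium and from there to the carbonyl carbon, and the excess Ti(OiPr)4 frees the catalyst from the product alkoxide. The (trimethylsilyl)methyl group stays on zinc because its hindered, silicon-stabilised carbon migrates far more slowly than a primary alkyl group, and it has no β-hydrogen to give up. The closest known reaction type is the Ti(OiPr)4/bis(trifluoromethanesulfonamide)-catalysed addition of mixed functionalised alkyl[(trimethylsilyl)methyl]zinc reagents to aliphatic and α-silyloxy aldehydes. No ring closes. The one new stereocenter, C6' (C3 of 15), is under catalyst control: the (1S,2S) ligand should direct the alkyl group to the Re face of 14, which corresponds to R because the order O > C7' > C5' > H matches the standard case. The step needs enantioface selection and clean 1,2-addition; 14 cannot enolise, its α-silyloxy group raises the electrophilicity of the carbonyl against the bulk of the quaternary carbon, and the large CMe2(OSiEt3) group set against hydrogen gives the catalyst a clear size difference. The ether oxygen of 10 is six atoms from zinc and held away by the E alkene, so it cannot chelate and erode selectivity, and the alkene and the benzyl-type ether are inert to zinc and titanium alkoxides. Holding −20 °C should suppress β-hydride transfer from the alkyl chain, the reduction pathway open to a hindered aldehyde.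

Step 10
Reactants: 15 (R,E)-8-[(4-methoxybenzyl)oxy]-2,6-dimethyl-2-(triethylsilyloxy)oct-6-en-3-ol
Product: 16 (R,E)-3,7-dimethyl-7-(triethylsilyloxy)oct-2-ene-1,6-diol
Conditions: DDQ (1.1 equiv), CH2Cl2–H2O (pH 7, KH2PO4/K2HPO4), 0 °C
Reagents that add atoms: none
Why: Oxidative cleavage of a 4-methoxybenzyl ether by hydride abstraction with DDQ and hydrolysis of the oxocarbenium ion. The buffer keeps the tertiary silyl ether, and a small excess of oxidant spares the allylic alcohol and the alkene.

Step 11
Reactants: 16 (R,E)-3,7-dimethyl-7-(triethylsilyloxy)oct-2-ene-1,6-diol; 17 umbelliferone (7-hydroxy-2H-chromen-2-one)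
Product: 18 7-{[(R,E)-6-hydroxy-3,7-dimethyl-7-(triethylsilyloxy)oct-2-en-1-yl]oxy}-2H-chromen-2-one
Conditions: PPh3, DIAD, THF, 0 °C to rt
Reagents that add atoms: none
Why: Mitsunobu reaction: the primary allylic hydroxyl is activated as its alkoxyphosphonium salt and displaced at the primary carbon by the acidic phenol of 17. The C6' hydroxyl, secondary and next to a quaternary carbon, is too hindered to be activated, so C6' keeps its configuration.

Step 12
Reactants: 19 2,4-dihydroxybenzaldehyde; 20 geranyl bromide ((E)-1-bromo-3,7-dimethylocta-2,6-diene)
Product: 21 4-{[(E)-3,7-dimethylocta-2,6-dien-1-yl]oxy}-2-hydroxybenzaldehyde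
Conditions: K2CO3 (1 equiv), acetone, rt
Reagents that add atoms: none
Why: Williamson etherification. The 4-hydroxyl, para to the formyl group, is the more acidic and is not held in the hydrogen bond that ties the 2-hydroxyl to the carbonyl, so one equivalent of mild base alkylates it selectively at the primary allylic carbon.

Step 13
Reactants: 21 4-{[(E)-3,7-dimethylocta-2,6-dien-1-yl]oxy}-2-hydroxybenzaldehyde
Product: 22 methyl (E)-3-(4-{[(E)-3,7-dimethylocta-2,6-dien-1-yl]oxy}-2-hydroxyphenyl)acrylate
Conditions: Ph3P=CHCO2Me, CH2Cl2, rt, dark
Reagents that add atoms: methyl (triphenylphosphoranylidene)acetate, COC(=O)C=P(c1ccccc1)(c1ccccc1)c1ccccc1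
Why: Wittig reaction of a stabilised ylide, which tolerates the free ortho-phenol and favours the E alkene. Any Z isomer would lactonise and be removed on chromatography.

Step 14
Reactants: 22 methyl (E)-3-(4-{[(E)-3,7-dimethylocta-2,6-dien-1-yl]oxy}-2-hydroxyphenyl)acrylate
Product: 23 (E)-3-(4-{[(E)-3,7-dimethylocta-2,6-dien-1-yl]oxy}-2-hydroxyphenyl)acrylic acid
Conditions: LiOH, THF–MeOH–H2O, 40 °C; then cold dilute HCl to pH 3
Reagents that add atoms: lithium hydroxide, [Li+].[OH-]
Why: Saponification of the methyl ester, in which hydroxide supplies the new carboxyl oxygen. The E geometry is kept, the E acid cannot lactonise on acidification, and the geranyl ether is stable to base.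

Step 15
Reactants: 23 (E)-3-(4-{[(E)-3,7-dimethylocta-2,6-dien-1-yl]oxy}-2-hydroxyphenyl)acrylic acid
Product: 25 (E)-3-[2-(tert-butyldimethylsilyloxy)-4-{[(E)-3,7-dimethylocta-2,6-dien-1-yl]oxy}phenyl]acrylic acid, via silyl ester silyl ether 24 (not isolated)
Conditions: TBSCl (2.5 equiv), imidazole, DMF, rt; then AcOH–THF–H2O, rt
Reagents that add atoms: tert-butyldimethylsilyl chloride, CC(C)(C)[Si](C)(C)Cl
Why: Silylation of both acidic hydroxyls, then selective hydrolysis of the silyl ester, which is far more labile to aqueous acid than the aryl silyl ether.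

Step 16
Reactants: 25 (E)-3-[2-(tert-butyldimethylsilyloxy)-4-{[(E)-3,7-dimethylocta-2,6-dien-1-yl]oxy}phenyl]acrylic acid; 18 7-{[(R,E)-6-hydroxy-3,7-dimethyl-7-(triethylsilyloxy)oct-2-en-1-yl]oxy}-2H-chromen-2-one
Product: 27 (R,E)-2,6-dimethyl-8-[(2-oxo-2H-chromen-7-yl)oxy]-2-(triethylsilyloxy)oct-6-en-3-yl (E)-3-[2-(tert-butyldimethylsilyloxy)-4-{[(E)-3,7-dimethylocta-2,6-dien-1-yl]oxy}phenyl]acrylate, via mixed anhydride 26 (not isolated)
Conditions: 2,4,6-trichlorobenzoyl chloride, Et3N, toluene, rt; then 18, DMAP, toluene, rt to 40 °C, dark
Reagents that add atoms: none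
Why: Yamaguchi esterification: DMAP attacks the unhindered cinnamoyl carbonyl of the mixed anhydride, and the acylpyridinium ion acylates the C6' hydroxyl with retention, because the C–O bond of the alcohol is never broken. The tertiary oxygen and the phenol are both blocked by silicon, so only one ester can form.

Step 17
Reactants: 27 (R,E)-2,6-dimethyl-8-[(2-oxo-2H-chromen-7-yl)oxy]-2-(triethylsilyloxy)oct-6-en-3-yl (E)-3-[2-(tert-butyldimethylsilyloxy)-4-{[(E)-3,7-dimethylocta-2,6-dien-1-yl]oxy}phenyl]acrylate
Product: 28 (R,E)-2-hydroxy-2,6-dimethyl-8-[(2-oxo-2H-chromen-7-yl)oxy]oct-6-en-3-yl (E)-3-(4-{[(E)-3,7-dimethylocta-2,6-dien-1-yl]oxy}-2-hydroxyphenyl)acrylate (CNP0360403.1)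
Conditions: TBAF, AcOH (1:1), THF, 0 °C to rt, dark
Reagents that add atoms: none
Why: Fluoride cleavage of the aryl and the tertiary alkyl silyl ether in one operation. Acetic acid buffers the phenoxide and alkoxide so that acyl migration from C6' to C7' and opening of the coumarin should not occur, and light is excluded to keep the cinnamate E.

## Compound list

1 | but-3-yn-1-ol | C#CCCO | starting material
2 | tert-butyl(but-3-yn-1-yloxy)dimethylsilane | C#CCCO[Si](C)(C)C(C)(C)C | intermediate
3 | [(E)-4-(tert-butyldimethylsilyloxy)-2-methylbut-1-en-1-yl]dimethylalane | C[Al](C)/C=C(\C)CCO[Si](C)(C)C(C)(C)C | intermediate (not isolated)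
4 | lithium butyl[(E)-4-(tert-butyldimethylsilyloxy)-2-methylbut-1-en-1-yl]dimethylaluminate | [Li+].CCCC[Al-](C)(C)/C=C(\C)CCO[Si](C)(C)C(C)(C)C | intermediate (not isolated)
5 | (E)-5-(tert-butyldimethylsilyloxy)-3-methylpent-2-en-1-ol | OC/C=C(\C)CCO[Si](C)(C)C(C)(C)C | intermediate
6 | tert-butyl({(E)-5-[(4-methoxybenzyl)oxy]-3-methylpent-3-en-1-yl}oxy)dimethylsilane | COc1ccc(COC/C=C(\C)CCO[Si](C)(C)C(C)(C)C)cc1 | intermediate
7 | (E)-5-[(4-methoxybenzyl)oxy]-3-methylpent-3-en-1-ol | COc1ccc(COC/C=C(\C)CCO)cc1 | intermediate
8 | 1-({[(E)-5-iodo-3-methylpent-2-en-1-yl]oxy}methyl)-4-methoxybenzene | COc1ccc(COC/C=C(\C)CCI)cc1 | intermediate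
9 | {(E)-5-[(4-methoxybenzyl)oxy]-3-methylpent-3-en-1-yl}zinc iodide | I[Zn]CC/C(C)=C/COCc1ccc(OC)cc1 | intermediate (not isolated)
10 | {(E)-5-[(4-methoxybenzyl)oxy]-3-methylpent-3-en-1-yl}[(trimethylsilyl)methyl]zinc | C[Si](C)(C)C[Zn]CC/C(C)=C/COCc1ccc(OC)cc1 | intermediate
11 | methyl 2-hydroxy-2-methylpropanoate (methyl 2-hydroxyisobutyrate) | COC(=O)C(C)(C)O | starting material
12 | methyl 2-methyl-2-(triethylsilyloxy)propanoate | COC(=O)C(C)(C)O[Si](CC)(CC)CC | intermediate
13 | diisobutyl[1-methoxy-2-methyl-2-(triethylsilyloxy)propoxy]alane | COC(O[Al](CC(C)C)CC(C)C)C(C)(C)O[Si](CC)(CC)CC | intermediate (not isolated)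
14 | 2-methyl-2-(triethylsilyloxy)propanal | CC(C)(O[Si](CC)(CC)CC)C=O | intermediate
15 | (R,E)-8-[(4-methoxybenzyl)oxy]-2,6-dimethyl-2-(triethylsilyloxy)oct-6-en-3-ol | COc1ccc(COC/C=C(\C)CC[C@@H](O)C(C)(C)O[Si](CC)(CC)CC)cc1 | intermediate
16 | (R,E)-3,7-dimethyl-7-(triethylsilyloxy)oct-2-ene-1,6-diol | OC/C=C(\C)CC[C@@H](O)C(C)(C)O[Si](CC)(CC)CC | intermediate
17 | umbelliferone (7-hydroxy-2H-chromen-2-one) | Oc1ccc2ccc(=O)oc2c1 | starting material
18 | 7-{[(R,E)-6-hydroxy-3,7-dimethyl-7-(triethylsilyloxy)oct-2-en-1-yl]oxy}-2H-chromen-2-one | O=c1ccc2ccc(OC/C=C(\C)CC[C@@H](O)C(C)(C)O[Si](CC)(CC)CC)cc2o1 | intermediate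
19 | 2,4-dihydroxybenzaldehyde | O=Cc1ccc(O)cc1O | starting material
20 | geranyl bromide ((E)-1-bromo-3,7-dimethylocta-2,6-diene) | CC(C)=CCC/C(C)=C/CBr | starting material
21 | 4-{[(E)-3,7-dimethylocta-2,6-dien-1-yl]oxy}-2-hydroxybenzaldehyde | CC(C)=CCC/C(C)=C/COc1ccc(C=O)c(O)c1 | intermediate
22 | methyl (E)-3-(4-{[(E)-3,7-dimethylocta-2,6-dien-1-yl]oxy}-2-hydroxyphenyl)acrylate | CC(C)=CCC/C(C)=C/COc1ccc(/C=C/C(=O)OC)c(O)c1 | intermediate
23 | (E)-3-(4-{[(E)-3,7-dimethylocta-2,6-dien-1-yl]oxy}-2-hydroxyphenyl)acrylic acid | CC(C)=CCC/C(C)=C/COc1ccc(/C=C/C(=O)O)c(O)c1 | intermediate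
24 | tert-butyldimethylsilyl (E)-3-[2-(tert-butyldimethylsilyloxy)-4-{[(E)-3,7-dimethylocta-2,6-dien-1-yl]oxy}phenyl]acrylate | CC(C)=CCC/C(C)=C/COc1ccc(/C=C/C(=O)O[Si](C)(C)C(C)(C)C)c(O[Si](C)(C)C(C)(C)C)c1 | intermediate (not isolated)
25 | (E)-3-[2-(tert-butyldimethylsilyloxy)-4-{[(E)-3,7-dimethylocta-2,6-dien-1-yl]oxy}phenyl]acrylic acid | CC(C)=CCC/C(C)=C/COc1ccc(/C=C/C(=O)O)c(O[Si](C)(C)C(C)(C)C)c1 | intermediate
26 | (E)-3-[2-(tert-butyldimethylsilyloxy)-4-{[(E)-3,7-dimethylocta-2,6-dien-1-yl]oxy}phenyl]acrylic 2,4,6-trichlorobenzoic anhydride | CC(C)=CCC/C(C)=C/COc1ccc(/C=C/C(=O)OC(=O)c2c(Cl)cc(Cl)cc2Cl)c(O[Si](C)(C)C(C)(C)C)c1 | intermediate (not isolated)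
27 | (R,E)-2,6-dimethyl-8-[(2-oxo-2H-chromen-7-yl)oxy]-2-(triethylsilyloxy)oct-6-en-3-yl (E)-3-[2-(tert-butyldimethylsilyloxy)-4-{[(E)-3,7-dimethylocta-2,6-dien-1-yl]oxy}phenyl]acrylate | CC(C)=CCC/C(C)=C/COc1ccc(/C=C/C(=O)O[C@H](CC/C(C)=C/COc2ccc3ccc(=O)oc3c2)C(C)(C)O[Si](CC)(CC)CC)c(O[Si](C)(C)C(C)(C)C)c1 | intermediate
28 | (R,E)-2-hydroxy-2,6-dimethyl-8-[(2-oxo-2H-chromen-7-yl)oxy]oct-6-en-3-yl (E)-3-(4-{[(E)-3,7-dimethylocta-2,6-dien-1-yl]oxy}-2-hydroxyphenyl)acrylate (CNP0360403.1) | CC(C)=CCC/C(C)=C/COc1ccc(/C=C/C(=O)O[C@H](CC/C(C)=C/COc2ccc3ccc(=O)oc3c2)C(C)(C)O)c(O)c1 | target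

## Step count and risks

Total: 17 steps. Longest linear sequence: 11 steps (steps 1–6, 9, 10, 11, 16, 17, from but-3-yn-1-ol). The aldehyde branch (steps 7, 8) and the acid branch (steps 12–15) are convergent.

Least certain steps:

**Step 9 (key step).**
- Risk: alkyl transfer to the neopentyl-type carbonyl of 14 may be slow, so that β-hydride reduction of the aldehyde competes. Facial discrimination on an α-quaternary α-silyloxy aldehyde may be lower than on the usual substrates, or follow the opposite sense to the model assumed. Traces of lithium halide carried over with 10 could open an uncatalysed, unselective background addition.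
- Fallback, from 8 and 14, returning at 15: iodide 8 is converted by iodine–lithium exchange (t-BuLi, Et2O–pentane, −78 °C) into {(E)-5-[(4-methoxybenzyl)oxy]-3-methylpent-3-en-1-yl}lithium F1, which is added to 14 to give the racemic alcohol (E)-8-[(4-methoxybenzyl)oxy]-2,6-dimethyl-2-(triethylsilyloxy)oct-6-en-3-ol F2. Oxidation with Dess–Martin periodinane (NaHCO3, CH2Cl2) gives the ketone (E)-8-[(4-methoxybenzyl)oxy]-2,6-dimethyl-2-(triethylsilyloxy)oct-6-en-3-one F3. Corey–Bakshi–Shibata reduction with (S)-1-methyl-3,3-diphenyltetrahydro-1H,3H-pyrrolo[1,2-c][1,3,2]oxazaborole and catecholborane (toluene, −78 °C) then sets C6'. The CMe2(OSiEt3) group acts as the large substituent and the CH2 chain as the small one, which by the standard model corresponds to R, and the route is rejoined at 15. Catecholborane is chosen so that the trisubstituted alkene is not hydroborated.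

**Step 6.**
- Risk: incomplete zinc insertion or Wurtz-type coupling of the primary iodide, and incomplete removal of LiI and THF, which would then erode the selectivity of step 9. Radical intermediates at the zinc surface could also scramble the alkene geometry through reversible homoallyl–cyclopropylcarbinyl rearrangement.
- Fallback, from 8, returning at 15: iodide 8 is heated with neat Et2Zn and catalytic CuI (50 °C), which gives ethyl{(E)-5-[(4-methoxybenzyl)oxy]-3-methylpent-3-en-1-yl}zinc F4 by iodine–zinc exchange. Removal of EtI and excess Et2Zn under vacuum then drives ligand redistribution to the homoleptic bis{(E)-5-[(4-methoxybenzyl)oxy]-3-methylpent-3-en-1-yl}zinc F5, two molecules of 8 going into each molecule of F5. This reagent is free of lithium salts and THF; in toluene it is used with 14 under the Ti(OiPr)4/bis(sulfonamide) conditions of step 9 to reach 15, at the price of one of its two chains.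

**Step 2.**
- Risk: incomplete capture of the alkenylaluminium species by formaldehyde (protonolysis on work-up would return the simple alkene), and a minor regioisomer from methylalumination.
- Fallback, from 2, returning at 5: after the same methylalumination, alane 3 is trapped with ClCO2Et, a more dependable electrophile, to give ethyl (E)-5-(tert-butyldimethylsilyloxy)-3-methylpent-2-enoate F6. Reduction with i-Bu2AlH (CH2Cl2, −78 °C) gives 5 with the E geometry intact.

**Step 16.**
- Risk: sluggish acylation of the hindered C6' hydroxyl next to the silylated quaternary carbon; forcing conditions could cause silyl migration from O7' to O6' or isomerisation of the cinnamate.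
- Fallback, from 18 and 21, returning at 27: 18 is acylated with the small, unhindered diethylphosphonoacetic acid (EDC, DMAP, CH2Cl2) to give (R,E)-2,6-dimethyl-8-[(2-oxo-2H-chromen-7-yl)oxy]-2-(triethylsilyloxy)oct-6-en-3-yl 2-(diethoxyphosphoryl)acetate F7. Aldehyde 21 is silylated (TBSCl, imidazole, DMF) to 2-(tert-butyldimethylsilyloxy)-4-{[(E)-3,7-dimethylocta-2,6-dien-1-yl]oxy}benzaldehyde F8. A Horner–Wadsworth–Emmons reaction of F7 with F8 (LiCl, i-Pr2NEt, MeCN, rt) builds the E cinnamate directly and rejoins the route at 27.

## Further compounds

F1 | step 9 | {(E)-5-[(4-methoxybenzyl)oxy]-3-methylpent-3-en-1-yl}lithium | [Li]CC/C(C)=C/COCc1ccc(OC)cc1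
F2 | step 9 | racemic (E)-8-[(4-methoxybenzyl)oxy]-2,6-dimethyl-2-(triethylsilyloxy)oct-6-en-3-ol | COc1ccc(COC/C=C(\C)CCC(O)C(C)(C)O[Si](CC)(CC)CC)cc1
F3 | step 9 | (E)-8-[(4-methoxybenzyl)oxy]-2,6-dimethyl-2-(triethylsilyloxy)oct-6-en-3-one | COc1ccc(COC/C=C(\C)CCC(=O)C(C)(C)O[Si](CC)(CC)CC)cc1
F4 | step 6 | ethyl{(E)-5-[(4-methoxybenzyl)oxy]-3-methylpent-3-en-1-yl}zinc | CC[Zn]CC/C(C)=C/COCc1ccc(OC)cc1
F5 | step 6 | bis{(E)-5-[(4-methoxybenzyl)oxy]-3-methylpent-3-en-1-yl}zinc | COc1ccc(COC/C=C(\C)CC[Zn]CC/C(C)=C/COCc2ccc(OC)cc2)cc1
F6 | step 2 | ethyl (E)-5-(tert-butyldimethylsilyloxy)-3-methylpent-2-enoate | CCOC(=O)/C=C(\C)CCO[Si](C)(C)C(C)(C)C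
F7 | step 16 | (R,E)-2,6-dimethyl-8-[(2-oxo-2H-chromen-7-yl)oxy]-2-(triethylsilyloxy)oct-6-en-3-yl 2-(diethoxyphosphoryl)acetate | CCOP(=O)(CC(=O)O[C@H](CC/C(C)=C/COc1ccc2ccc(=O)oc2c1)C(C)(C)O[Si](CC)(CC)CC)OCC
F8 | step 16 | 2-(tert-butyldimethylsilyloxy)-4-{[(E)-3,7-dimethylocta-2,6-dien-1-yl]oxy}benzaldehyde | CC(C)=CCC/C(C)=C/COc1ccc(C=O)c(O[Si](C)(C)C(C)(C)C)c1
A1 | alternative 1 | 3-({(E)-3-methyl-5-[(R)-2,2,5,5-tetramethyl-1,3-dioxolan-4-yl]pent-2-en-1-yl}oxy)phenyl propiolate | C#CC(=O)Oc1cccc(OC/C=C(\C)CC[C@H]2OC(C)(C)OC2(C)C)c1
A2 | alternative 1 | 7-({(E)-3-methyl-5-[(R)-2,2,5,5-tetramethyl-1,3-dioxolan-4-yl]pent-2-en-1-yl}oxy)-2H-chromen-2-one | CC1(C)O[C@H](CC/C(C)=C/COc2ccc3ccc(=O)oc3c2)C(C)(C)O1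
A3 | alternative 2 | (R)-4-(but-3-yn-1-yl)-2,2,5,5-tetramethyl-1,3-dioxolane | C#CCC[C@H]1OC(C)(C)OC1(C)C
A4 | alternative 2 | (E)-3-methyl-5-[(R)-2,2,5,5-tetramethyl-1,3-dioxolan-4-yl]pent-2-en-1-ol | OC/C=C(\C)CC[C@H]1OC(C)(C)OC1(C)C
A5 | alternative 3 | racemic 7-[(2-hydroxy-3-methylbut-3-en-1-yl)oxy]-2H-chromen-2-one | C=C(C)C(O)COc1ccc2ccc(=O)oc2c1
A6 | alternative 3 | 3,3-dimethoxy-2-methylbutan-2-ol | COC(C)(OC)C(C)(C)O
A7 | alternative 3 | 7-{[(E)-7-hydroxy-3,7-dimethyl-6-oxooct-2-en-1-yl]oxy}-2H-chromen-2-one | CC(C)(O)C(=O)CC/C(C)=C/COc1ccc2ccc(=O)oc2c1
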